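**Plan**

- Retrosynthesis: ring A is cut at the bond between its propyl-bearing carbon C1 and a neighbouring CH carbon (an aldol bond), which unfolds it to the 3-aryloxynonane-2,4,6-trione 9. The chain of 9 is then cut at the C5–C6 acyl bond (butanoyl donor) and at the C3–O ether bond (phenoxide plus 3-chloropentane-2,4-dione). The ring B side chain is cut at Cα–Cβ back to the aldehyde of 3,4-dihydroxy-5-methoxybenzaldehyde.
- Enabling feature: ring A carries propyl on C1 and oxygen on C3, C4 and C5. This is the pattern of a nonane-2,4,6-trione folded C1 to C6 with the ether oxygen already on chain C3 (ring A C4), so the hindered diaryl ether is never made on an aromatic carbon of ring A.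
- Forward: ring B is bought. O4 is benzylated, the aldehyde masked, O3 alkylated with the chlorodiketone, the diketone dianion butanoylated, and ring A (the only ring made) folded by aldol condensation.
- Endgame: O-methylation and unmasking, Wittig homologation, hydrogenation with debenzylation, and ester reduction.
- Stereochemistry: the target has no stereocentre. C3 of 9 is racemic and becomes sp2 on aromatisation, and the alkene geometry of 16 is erased by hydrogenation.

Key step: step 5

Remark: N-methoxy-N-methylbutanamide is taken as the purchasable butanoyl donor in place of an enolisable butanoate ester, because its tetrahedral adduct keeps the acidic triketone from quenching the dianion.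

**Route**

Step 1
Reactants: 1 3,4-dihydroxy-5-methoxybenzaldehyde; 2 benzyl bromide
Product: 3 4-(benzyloxy)-3-hydroxy-5-methoxybenzaldehyde
Conditions: BnBr (1.05 equiv), Li2CO3, DMF, 45 °C
Reagents that add atoms: benzyl bromide (2), BrCc1ccccc1
Why: Williamson etherification under weak-base control, in which only the 4-OH (para to the formyl group and so the more acidic phenol) is ionised by Li2CO3, so benzylation should occur there and leave O3 free.

Step 2
Reactants: 3 4-(benzyloxy)-3-hydroxy-5-methoxybenzaldehyde; 4 ethane-1,2-diol
Product: 5 2-(benzyloxy)-5-(1,3-dioxolan-2-yl)-3-methoxyphenol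
Conditions: ethane-1,2-diol, p-TsOH·H2O (cat.), toluene, reflux (Dean–Stark); Et3N quench
Reagents that add atoms: ethane-1,2-diol (4), OCCO
Why: Acid-catalysed acetalisation with azeotropic removal of water should turn the aldehyde into a base-stable 1,3-dioxolane without touching the phenol or the benzyl ether.

Step 3
Reactants: 5 2-(benzyloxy)-5-(1,3-dioxolan-2-yl)-3-methoxyphenol; 6 3-chloropentane-2,4-dione
Product: 7 3-[2-(benzyloxy)-5-(1,3-dioxolan-2-yl)-3-methoxyphenoxy]pentane-2,4-dione
Conditions: Cs2CO3, acetone, 50 °C
Reagents that add atoms: 3-chloropentane-2,4-dione (6), CC(=O)C(Cl)C(C)=O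
Why: Williamson-type SN2 displacement of chloride from the carbon flanked by two carbonyl groups by the caesium phenoxide, a well-used entry to 3-aryloxypentane-2,4-diones, should place the ether oxygen on the carbon that becomes C4 of ring A.

Step 4
Reactants: 7 3-[2-(benzyloxy)-5-(1,3-dioxolan-2-yl)-3-methoxyphenoxy]pentane-2,4-dione; 8 N-methoxy-N-methylbutanamide
Product: 9 3-[2-(benzyloxy)-5-(1,3-dioxolan-2-yl)-3-methoxyphenoxy]nonane-2,4,6-trione (racemic at C3, largely enolised)
Conditions: LiN(iPr)2 (2.1 equiv), THF, −78 to 0 °C; then 8, −78 to −20 °C; aq NH4Cl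
Reagents that add atoms: N-methoxy-N-methylbutanamide (8), CCCC(=O)N(C)OC
Why: Harris–Hauser dianion acylation, in which the first equivalent of amide base removes the C3 proton and the second a proton of one of the two equivalent methyl groups, and the terminal carbanion should add to the N-methoxy-N-methylamide to give a chelated adduct that releases the triketone only on work-up.

Step 5
Reactants: 9 3-[2-(benzyloxy)-5-(1,3-dioxolan-2-yl)-3-methoxyphenoxy]nonane-2,4,6-trione
Product: 11 2-[2-(benzyloxy)-5-(1,3-dioxolan-2-yl)-3-methoxyphenoxy]-5-propylbenzene-1,3-diol, via cyclic aldol 10 (not isolated)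
Conditions: 0.5 M aq KOH (3 equiv), THF, degassed, Ar, 0 °C to rt; then AcOH to pH 6–7, 0 °C
Reagents that add atoms: none
Why: Hydroxide converts 9 into its enolates; the carbanion at the terminal methyl C1 adds to the C6 ketone, the cyclic aldol 10 (a 2-aryloxy-5-hydroxycyclohexane-1,3-dione) loses water by E1cB elimination, and the cyclohexenedione tautomerises irreversibly to the resorcinol. The closest known reaction is the base-induced aldol cyclisation of heptane-2,4,6-trione and its homologues to 5-alkylresorcinols, the classical laboratory model of polyketide folding. The six-membered carbocycle closes in the 6-(enolendo)-exo-trig mode, chain atoms C1 to C6 becoming the ring. No stereocentre is created, and the racemic C3 centre of 9 becomes the sp2 carbon that bears the ether oxygen. The step needs C1 rather than the C7 methylene as nucleophile and needs cyclisation to outrun retro-Claisen loss of the acetyl group. The primary carbanion is the less hindered one and its aldol 10 has no contiguous trisubstitution (attack of C7 on C2 would lead to a crowded 4-aryloxy-6-ethyl-5-methylresorcinol), while cold dilute hydroxide under argon keeps the triketone as an enolate that resists hydroxide addition, and aromatisation removes 11 from all equilibria.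

Step 6
Reactants: 11 2-[2-(benzyloxy)-5-(1,3-dioxolan-2-yl)-3-methoxyphenoxy]-5-propylbenzene-1,3-diol; 12 iodomethane
Product: 14 4-(benzyloxy)-3-(2,6-dimethoxy-4-propylphenoxy)-5-methoxybenzaldehyde, via bis(methyl ether) acetal 13 (not isolated)
Conditions: MeI, K2CO3, acetone, 50 °C; filter, concentrate; then 1 M aq HCl, THF, rt
Reagents that add atoms: iodomethane (12), CI; water, O
Why: Williamson O-methylation of both resorcinol hydroxyls followed by acid-catalysed acetal hydrolysis of the crude ether should give the aldehyde, the aryl benzyl ether and the diaryl ether being stable to cold dilute HCl.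

Step 7
Reactants: 14 4-(benzyloxy)-3-(2,6-dimethoxy-4-propylphenoxy)-5-methoxybenzaldehyde; 15 ethyl (triphenylphosphoranylidene)acetate
Product: 16 ethyl (E)-3-[4-(benzyloxy)-3-(2,6-dimethoxy-4-propylphenoxy)-5-methoxyphenyl]prop-2-enoate
Conditions: 15 (1.3 equiv), toluene, 80 °C
Reagents that add atoms: ethyl (triphenylphosphoranylidene)acetate (15), CCOC(=O)C=P(c1ccccc1)(c1ccccc1)c1ccccc1
Why: Wittig olefination with a stabilised ylide should give the (E)-cinnamate, whose geometry is of no consequence because the alkene is reduced in the next step.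

Step 8
Reactants: 16 ethyl (E)-3-[4-(benzyloxy)-3-(2,6-dimethoxy-4-propylphenoxy)-5-methoxyphenyl]prop-2-enoate
Product: 17 ethyl 3-[3-(2,6-dimethoxy-4-propylphenoxy)-4-hydroxy-5-methoxyphenyl]propanoate
Conditions: H2 (1 atm), 10% Pd/C, EtOAc–EtOH, rt
Reagents that add atoms: none
Why: Heterogeneous catalytic hydrogenation should saturate the conjugated alkene and cleave the aryl benzyl ether by hydrogenolysis in one operation, leaving the methyl ethers, the diaryl ether and the ester untouched.

Step 9
Reactants: 17 ethyl 3-[3-(2,6-dimethoxy-4-propylphenoxy)-4-hydroxy-5-methoxyphenyl]propanoate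
Product: 18 3-[3-(2,6-dimethoxy-4-propylphenoxy)-4-hydroxy-5-methoxyphenyl]propan-1-ol
Conditions: LiAlH4 (2.5 equiv), THF, 0 °C to rt; then 1 M aq HCl, 0 °C
Reagents that add atoms: none
Why: Hydride reduction of the ester to the primary alcohol with excess LiAlH4 should give the target, one hydride being spent on the phenol, which is returned on acidic work-up.

**Compound list**

1 | 3,4-dihydroxy-5-methoxybenzaldehyde | COc1cc(C=O)cc(O)c1O | starting material
2 | benzyl bromide | BrCc1ccccc1 | starting material
3 | 4-(benzyloxy)-3-hydroxy-5-methoxybenzaldehyde | COc1cc(C=O)cc(O)c1OCc1ccccc1 | intermediate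
4 | ethane-1,2-diol | OCCO | starting material
5 | 2-(benzyloxy)-5-(1,3-dioxolan-2-yl)-3-methoxyphenol | COc1cc(C2OCCO2)cc(O)c1OCc1ccccc1 | intermediate
6 | 3-chloropentane-2,4-dione | CC(=O)C(Cl)C(C)=O | starting material
7 | 3-[2-(benzyloxy)-5-(1,3-dioxolan-2-yl)-3-methoxyphenoxy]pentane-2,4-dione | CC(=O)C(Oc1cc(C2OCCO2)cc(OC)c1OCc1ccccc1)C(C)=O | intermediate
8 | N-methoxy-N-methylbutanamide | CCCC(=O)N(C)OC | starting material
9 | 3-[2-(benzyloxy)-5-(1,3-dioxolan-2-yl)-3-methoxyphenoxy]nonane-2,4,6-trione (racemic at C3, enolisable) | CCCC(=O)CC(=O)C(Oc1cc(C2OCCO2)cc(OC)c1OCc1ccccc1)C(C)=O | intermediate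
10 | 2-[2-(benzyloxy)-5-(1,3-dioxolan-2-yl)-3-methoxyphenoxy]-5-hydroxy-5-propylcyclohexane-1,3-dione (cyclic aldol, cis/trans mixture about C2 and C5, not isolated) | CCCC1(O)CC(=O)C(Oc2cc(C3OCCO3)cc(OC)c2OCc2ccccc2)C(=O)C1 | intermediate
11 | 2-[2-(benzyloxy)-5-(1,3-dioxolan-2-yl)-3-methoxyphenoxy]-5-propylbenzene-1,3-diol | CCCc1cc(O)c(Oc2cc(C3OCCO3)cc(OC)c2OCc2ccccc2)c(O)c1 | intermediate
12 | iodomethane | CI | starting material
13 | 2-[4-(benzyloxy)-3-(2,6-dimethoxy-4-propylphenoxy)-5-methoxyphenyl]-1,3-dioxolane (not isolated) | CCCc1cc(OC)c(Oc2cc(C3OCCO3)cc(OC)c2OCc2ccccc2)c(OC)c1 | intermediate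
14 | 4-(benzyloxy)-3-(2,6-dimethoxy-4-propylphenoxy)-5-methoxybenzaldehyde | CCCc1cc(OC)c(Oc2cc(C=O)cc(OC)c2OCc2ccccc2)c(OC)c1 | intermediate
15 | ethyl (triphenylphosphoranylidene)acetate | CCOC(=O)C=P(c1ccccc1)(c1ccccc1)c1ccccc1 | starting material
16 | ethyl (E)-3-[4-(benzyloxy)-3-(2,6-dimethoxy-4-propylphenoxy)-5-methoxyphenyl]prop-2-enoate | CCCc1cc(OC)c(Oc2cc(/C=C/C(=O)OCC)cc(OC)c2OCc2ccccc2)c(OC)c1 | intermediate
17 | ethyl 3-[3-(2,6-dimethoxy-4-propylphenoxy)-4-hydroxy-5-methoxyphenyl]propanoate | CCCc1cc(OC)c(Oc2cc(CCC(=O)OCC)cc(OC)c2O)c(OC)c1 | intermediate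
18 | 3-[3-(2,6-dimethoxy-4-propylphenoxy)-4-hydroxy-5-methoxyphenyl]propan-1-ol | CCCc1cc(OC)c(Oc2cc(CCCO)cc(OC)c2O)c(OC)c1 | target

**Count and risks**

Total step count: 9. Longest linear sequence: 9 steps (1 to 18).

The three steps most likely to fail:

Step 5. Retro-Claisen loss of the acetyl group, attack by the C7 terminus instead of C1, or intermolecular condensation may outrun the intended fold. The fallback gives up the biomimetic closure and makes the diaryl ether by Ullmann coupling. It sets out from benzyl bromide 2, which O-benzylates commercial 4-hydroxy-3-iodo-5-methoxybenzaldehyde (K2CO3, DMF, rt) to 4-(benzyloxy)-3-iodo-5-methoxybenzaldehyde F1. F1 is then coupled with commercial 2,6-dimethoxy-4-propylphenol (CuI, picolinic acid, K3PO4, DMSO, 90–110 °C), and the coupling product is aldehyde 14, where the route is rejoined.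

Step 4. Proton transfer from the amide or from released product to the dianion, or sluggish addition of the hindered dianion, may stall the acylation. The fallback replaces acylation by aldol addition and oxidation. From diketone 7 the same dianion (LiN(iPr)2, THF, −78 °C) is added to butanal, a far better electrophile whose alkoxide adduct is not acidic, to give 3-[2-(benzyloxy)-5-(1,3-dioxolan-2-yl)-3-methoxyphenoxy]-6-hydroxynonane-2,4-dione F2 as a diastereomer mixture. Oxidation of the secondary alcohol (Dess–Martin periodinane, NaHCO3, CH2Cl2, rt) then returns to the route at triketone 9.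

Step 3. The hindered phenoxide may displace chloride slowly while carbonate deacetylates the chlorodiketone or the product. The fallback forms the same C–O bond by carbenoid O–H insertion. 3-Diazopentane-2,4-dione F3, made from pentane-2,4-dione by diazo transfer (4-acetamidobenzenesulfonyl azide, Et3N, MeCN), is decomposed with Rh2(OAc)4 (cat., CH2Cl2, reflux) in the presence of phenol 5. The insertion product is diketone 7, where the route is rejoined.

Further compounds
F1 | step 5 | 4-(benzyloxy)-3-iodo-5-methoxybenzaldehyde | COc1cc(C=O)cc(I)c1OCc1ccccc1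
F2 | step 4 | 3-[2-(benzyloxy)-5-(1,3-dioxolan-2-yl)-3-methoxyphenoxy]-6-hydroxynonane-2,4-dione (racemic diastereomer mixture) | CCCC(O)CC(=O)C(Oc1cc(C2OCCO2)cc(OC)c1OCc1ccccc1)C(C)=O
F3 | step 3 | 3-diazopentane-2,4-dione | CC(=O)C(=[N+]=[N-])C(C)=O
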